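**Strategy.** The plan cuts the bond between the prenyloxyphenyl ring and the adjacent diketone carbonyl. It exploits the ortho pair on the chromene benzene ring, the C7 hydroxyl and the C6 1,2-diketone: this unit is the ring-opened tautomer of a 2-aryl-2-hydroxybenzofuran-3(2H)-one, so the distal carbonyl carbon can be carried as the nucleophilic C2 methylene of a fused furanone. In one flask, Pd-catalysed α-arylation of tricyclic 4-methoxy-7,7-dimethylfuro[3,2-g]chromen-3(2H)-one with 1-bromo-4-(prenyloxy)benzene, enolate oxygenation and ring opening deliver the target. The furanone oxygen is the masked phenol, the same ring differentiates the three phloroglucinol oxygens, and no protecting group is used.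

Key step: step 5

Assumption: hemiketal 12 and benzil 13 are ring–chain tautomers, and the open, O–H···O=C chelated form drawn for the natural product is taken as the isolated one; the target has no stereocentre. Furanone 1 is taken as commercial.

Step 1
Reactants: 1 4,6-dihydroxy-1-benzofuran-3(2H)-one; 2 3-chloro-3-methylbut-1-yne
Product: 3 4-hydroxy-6-[(2-methylbut-3-yn-2-yl)oxy]-1-benzofuran-3(2H)-one
Conditions: CuCl2·2H2O (1 mol%), DBU (1.1 equiv), MeCN/DMF, 0 °C to rt
Reagents that add atoms: none
Why: Copper-catalysed propargylic etherification of a phenoxide (substitution of the tertiary propargylic chloride via a copper acetylide) should alkylate only the 6-hydroxyl, the more acidic and unhindered OH para to the C3 carbonyl, because the 4-hydroxyl is hydrogen-bonded to C3=O and one equivalent of base leaves the C2 methylene un-enolised.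

Step 2
Reactants: 3 4-hydroxy-6-[(2-methylbut-3-yn-2-yl)oxy]-1-benzofuran-3(2H)-one
Product: 6 4-hydroxy-7,7-dimethyl-7H-furo[3,2-g]chromen-3(2H)-one, via ortho-allenylphenol 4 (not isolated), via ortho-quinone methide 5 (not isolated)
Conditions: o-xylene (degassed), 140 °C, sealed tube
Reagents that add atoms: none
Why: Aromatic propargyl Claisen cascade ([3,3] shift and enolisation to 4, 1,5-hydrogen shift to 5, oxa-6π electrocyclisation), in which the shift should favour C5 over C7 because C5 is ortho to the C3=O-chelated 4-hydroxyl and para to the furanone oxygen (the behaviour of 2-hydroxy-4-propargyloxyaryl ketones), and the pyran should close on O6 because that keeps the O4–H···O=C3 hydrogen bond.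

Step 3
Reactants: 6 4-hydroxy-7,7-dimethyl-7H-furo[3,2-g]chromen-3(2H)-one
Product: 7 4-methoxy-7,7-dimethyl-7H-furo[3,2-g]chromen-3(2H)-one
Conditions: Me2SO4 (1.2 equiv), K2CO3 (2 equiv), acetone, reflux
Reagents that add atoms: dimethyl sulfate COS(=O)(=O)OC
Why: Williamson O-methylation, in which the phenoxide forms and reacts with the hard electrophile in preference to the C2 enolate (as in the O-methylation of the parent 4,6-dihydroxyfuranone 1), caps the hindered 4-hydroxyl that becomes the C5 methoxy group of the target.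

Step 4
Reactants: 8 4-bromophenol; 9 1-bromo-3-methylbut-2-ene (prenyl bromide)
Product: 10 1-bromo-4-[(3-methylbut-2-en-1-yl)oxy]benzene
Conditions: K2CO3, acetone, reflux
Reagents that add atoms: none
Why: Williamson ether synthesis, in which the phenoxide displaces the primary allylic bromide by SN2 at C1 and so gives the linear prenyl ether.

Step 5
Reactants: 7 4-methoxy-7,7-dimethyl-7H-furo[3,2-g]chromen-3(2H)-one; 10 1-bromo-4-[(3-methylbut-2-en-1-yl)oxy]benzene
Product: 13 ficucaricone C, via 2-arylfuranone 11 (not isolated), via cyclic hemiketal 12 (not isolated)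
Conditions: Pd2(dba)3 (2 mol%), XPhos (8 mol%), K3PO4 (2.5 equiv), toluene, 90 °C, argon; then 0 °C, THF, P(OEt)3 (1.2 equiv), O2 (1 atm); aq. NH4Cl
Reagents that add atoms: dioxygen O=O
Why: Oxidative addition of 10 to Pd(0)–XPhos, exchange of bromide for the potassium enolate of 7 and C–C reductive elimination at C2 give 11, which is then present as its aromatic 3-oxidobenzofuran enolate; under O2 this enolate is oxygenated at C2, triethyl phosphite reduces the hydroperoxide to hemiketal 12, and 12 opens by ring–chain tautomerism to the chelated hydroxy-diketone 13. The closest known reaction types are the Pd-catalysed α-arylation of cyclic aryl ketones and the α-hydroxylation of enolates with O2 and a phosphite, run here in one flask. No ring is closed: the furanone ring is opened, and the only new stereocentre (C2 of 11 and 12, formed racemic and uncontrolled) is erased in 13, which has none. C2 is the only enolisable position; a second arylation is held back because 11 is more acidic and its enolate more hindered than that of 7, and the bulky biarylphosphine should make insertion into the C–Br bond faster than ionisation of the trisubstituted prenyl ether. The weak base K3PO4 limits aldol self-condensation of 7 and benzilic-type rearrangement of 13, and triplet oxygen at 0 °C should react with the enolate but not with the chromene or prenyl double bonds.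

**Compound list**

1 | 4,6-dihydroxy-1-benzofuran-3(2H)-one | O=C1COc2cc(O)cc(O)c12 | starting material
2 | 3-chloro-3-methylbut-1-yne | CC(C)(Cl)C#C | starting material
3 | 4-hydroxy-6-[(2-methylbut-3-yn-2-yl)oxy]-1-benzofuran-3(2H)-one | O=C1COc2cc(OC(C)(C)C#C)cc(O)c12 | intermediate
4 | 4,6-dihydroxy-5-(3-methylbuta-1,2-dien-1-yl)-1-benzofuran-3(2H)-one (ortho-allenylphenol) | O=C1COc2cc(O)c(C=C=C(C)C)c(O)c12 | intermediate (not isolated)
5 | 4-hydroxy-5-(3-methylbut-2-en-1-ylidene)-1-benzofuran-3,6(2H,5H)-dione (ortho-quinone methide, exocyclic alkene geometry not defined) | O=C1COC2=CC(=O)C(=CC=C(C)C)C(O)=C12 | intermediate (not isolated)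
6 | 4-hydroxy-7,7-dimethyl-7H-furo[3,2-g]chromen-3(2H)-one (linear tricycle: furanone O1/C2/C3, hydroxyl on C4, pyran C5=C6–C7(Me)2–O8) | O=C1COc2cc3OC(C)(C)C=Cc3c(O)c12 | intermediate
7 | 4-methoxy-7,7-dimethyl-7H-furo[3,2-g]chromen-3(2H)-one | O=C1COc2cc3OC(C)(C)C=Cc3c(OC)c12 | intermediate
8 | 4-bromophenol | Oc1ccc(Br)cc1 | starting material
9 | 1-bromo-3-methylbut-2-ene (prenyl bromide) | CC(C)=CCBr | starting material
10 | 1-bromo-4-[(3-methylbut-2-en-1-yl)oxy]benzene | CC(C)=CCOc1ccc(Br)cc1 | intermediate
11 | racemic 4-methoxy-7,7-dimethyl-2-{4-[(3-methylbut-2-en-1-yl)oxy]phenyl}-7H-furo[3,2-g]chromen-3(2H)-one | O=C1C(c2ccc(OCC=C(C)C)cc2)Oc2cc3OC(C)(C)C=Cc3c(OC)c12 | intermediate (not isolated)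
12 | racemic 2-hydroxy-4-methoxy-7,7-dimethyl-2-{4-[(3-methylbut-2-en-1-yl)oxy]phenyl}-7H-furo[3,2-g]chromen-3(2H)-one (cyclic hemiketal) | O=C1C(O)(c2ccc(OCC=C(C)C)cc2)Oc2cc3OC(C)(C)C=Cc3c(OC)c12 | intermediate (not isolated)
13 | ficucaricone C, 1-(7-hydroxy-5-methoxy-2,2-dimethyl-2H-chromen-6-yl)-2-{4-[(3-methylbut-2-en-1-yl)oxy]phenyl}ethane-1,2-dione (achiral) | COc1c2c(cc(O)c1C(=O)C(=O)c1ccc(OCC=C(C)C)cc1)OC(C)(C)C=C2 | target

**Total step count:** 5
**Longest linear sequence:** 4 (steps 1, 2, 3, 5)

**Steps most likely to fail**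

1. Step 2. What may go wrong: the [3,3] shift is not site-selective and goes to C7 (between O6 and the furanone oxygen), or the pyran closes on O4, so that angular pyrans form. Fallback, a different way to fix the ring pattern: a para-Claisen (Claisen–Cope) shift in an open-chain ketone, which can only end on the carbon between the methoxy carbon and the 4-oxygen. The furanone is then not needed, and the same C–C bond is made by α-arylation of an acetyl group. It sets out from 9 and 10 and comes back to the route at 13. Commercial 1-(2,4-dihydroxy-6-methoxyphenyl)ethanone F1 is protected at its free 4-hydroxyl (MOMCl, i-Pr2NEt, CH2Cl2) to give 1-[2-hydroxy-6-methoxy-4-(methoxymethoxy)phenyl]ethanone F2. Prenylation of the chelated hydroxyl with 9 (K2CO3, DMF, 60 °C) should give 1-{2-methoxy-4-(methoxymethoxy)-6-[(3-methylbut-2-en-1-yl)oxy]phenyl}ethanone F3. Heating (N,N-diethylaniline, 190 °C) should move the prenyl group by two [3,3] shifts to the carbon para to that oxygen and give 1-[6-hydroxy-2-methoxy-4-(methoxymethoxy)-3-(3-methylbut-2-en-1-yl)phenyl]ethanone F4. Mild acid (HCl, MeOH, rt) should free 1-[4,6-dihydroxy-2-methoxy-3-(3-methylbut-2-en-1-yl)phenyl]ethanone F5. DDQ (benzene, reflux) should close the pyran on the only hydroxyl next to the prenyl group and give 1-(7-hydroxy-5-methoxy-2,2-dimethyl-2H-chromen-6-yl)ethanone F6. Pd-catalysed α-arylation of F6 with 10 (Pd2(dba)3, XPhos, LiHMDS 3.2 equiv, THF, 65 °C) should give the deoxybenzoin 1-(7-hydroxy-5-methoxy-2,2-dimethyl-2H-chromen-6-yl)-2-{4-[(3-methylbut-2-en-1-yl)oxy]phenyl}ethanone F7. Base-mediated aerobic oxidation of its methylene (Cs2CO3, O2, DMSO, rt) should then give 13.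

2. Step 5. What may go wrong: Pd(0) ionises the prenyl aryl ether (π-allyl formation), so that the enolate is prenylated instead of arylated and the catalyst is diverted. Fallback, a change of fragment and end game: the aryl partner carries a silyl ether through the Pd step and the prenyl group is put on last. It sets out from 7 and comes back to the route at 13. Commercial (4-bromophenoxy)tri(propan-2-yl)silane F8 and 7 under the conditions of step 5 should give, through the racemic 2-arylfuranone F9 and the racemic 2-hydroxy hemiketal F10 (neither isolated), the silyl-protected benzil 1-(7-hydroxy-5-methoxy-2,2-dimethyl-2H-chromen-6-yl)-2-{4-[tri(propan-2-yl)silyloxy]phenyl}ethane-1,2-dione F11. TBAF (THF, 0 °C) should free the diphenol 1-(7-hydroxy-5-methoxy-2,2-dimethyl-2H-chromen-6-yl)-2-(4-hydroxyphenyl)ethane-1,2-dione F12. Prenyl bromide 9 with K2CO3 (1.1 equiv) in acetone should then alkylate only the 4'-hydroxyl, because the 7-hydroxyl is hydrogen-bonded to the ketone and flanked by it, to give 13.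

3. Step 1. What may go wrong: the base-mediated alkylation loses site selectivity (C-alkylation at the acidic C2 methylene, alkylation of both hydroxyls), or the tertiary chloride eliminates. Fallback, a different pyran annulation that uses no alkyl halide and no stoichiometric base and replaces steps 1 and 2: it sets out from 1 and comes back to the route at 6. Heating 1 with commercial 1,1-diethoxy-3-methylbut-2-ene (3-picoline cat., xylene, 140 °C, ethanol distilled off) should give by acetal exchange at the 6-hydroxyl the mixed acetal 6-[(1-ethoxy-3-methylbut-2-en-1-yl)oxy]-4-hydroxy-1-benzofuran-3(2H)-one F13 (not isolated). Ionisation and recombination at C5 should give the benzylic ether 5-(1-ethoxy-3-methylbut-2-en-1-yl)-4,6-dihydroxy-1-benzofuran-3(2H)-one F14 (not isolated). F14 should lose ethanol to quinone methide 5, which closes to 6 as in step 2.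

**Further compounds**

F1 | step 2 | 1-(2,4-dihydroxy-6-methoxyphenyl)ethanone | CC(=O)c1c(O)cc(O)cc1OC
F2 | step 2 | 1-[2-hydroxy-6-methoxy-4-(methoxymethoxy)phenyl]ethanone | CC(=O)c1c(O)cc(OCOC)cc1OC
F3 | step 2 | 1-{2-methoxy-4-(methoxymethoxy)-6-[(3-methylbut-2-en-1-yl)oxy]phenyl}ethanone | CC(=O)c1c(OCC=C(C)C)cc(OCOC)cc1OC
F4 | step 2 | 1-[6-hydroxy-2-methoxy-4-(methoxymethoxy)-3-(3-methylbut-2-en-1-yl)phenyl]ethanone | CC(=O)c1c(O)cc(OCOC)c(CC=C(C)C)c1OC
F5 | step 2 | 1-[4,6-dihydroxy-2-methoxy-3-(3-methylbut-2-en-1-yl)phenyl]ethanone | CC(=O)c1c(O)cc(O)c(CC=C(C)C)c1OC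
F6 | step 2 | 1-(7-hydroxy-5-methoxy-2,2-dimethyl-2H-chromen-6-yl)ethanone | CC(=O)c1c(O)cc2OC(C)(C)C=Cc2c1OC
F7 | step 2 | 1-(7-hydroxy-5-methoxy-2,2-dimethyl-2H-chromen-6-yl)-2-{4-[(3-methylbut-2-en-1-yl)oxy]phenyl}ethanone | O=C(Cc1ccc(OCC=C(C)C)cc1)c1c(O)cc2OC(C)(C)C=Cc2c1OC
F8 | step 5 | (4-bromophenoxy)tri(propan-2-yl)silane | CC(C)[Si](Oc1ccc(Br)cc1)(C(C)C)C(C)C
F9 | step 5 | racemic 4-methoxy-7,7-dimethyl-2-{4-[tri(propan-2-yl)silyloxy]phenyl}-7H-furo[3,2-g]chromen-3(2H)-one | O=C1C(c2ccc(O[Si](C(C)C)(C(C)C)C(C)C)cc2)Oc2cc3OC(C)(C)C=Cc3c(OC)c12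
F10 | step 5 | racemic 2-hydroxy-4-methoxy-7,7-dimethyl-2-{4-[tri(propan-2-yl)silyloxy]phenyl}-7H-furo[3,2-g]chromen-3(2H)-one | O=C1C(O)(c2ccc(O[Si](C(C)C)(C(C)C)C(C)C)cc2)Oc2cc3OC(C)(C)C=Cc3c(OC)c12
F11 | step 5 | 1-(7-hydroxy-5-methoxy-2,2-dimethyl-2H-chromen-6-yl)-2-{4-[tri(propan-2-yl)silyloxy]phenyl}ethane-1,2-dione | COc1c2c(cc(O)c1C(=O)C(=O)c1ccc(O[Si](C(C)C)(C(C)C)C(C)C)cc1)OC(C)(C)C=C2
F12 | step 5 | 1-(7-hydroxy-5-methoxy-2,2-dimethyl-2H-chromen-6-yl)-2-(4-hydroxyphenyl)ethane-1,2-dione | COc1c2c(cc(O)c1C(=O)C(=O)c1ccc(O)cc1)OC(C)(C)C=C2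
F13 | step 1 | racemic 6-[(1-ethoxy-3-methylbut-2-en-1-yl)oxy]-4-hydroxy-1-benzofuran-3(2H)-one | O=C1COc2cc(OC(OCC)C=C(C)C)cc(O)c12
F14 | step 1 | racemic 5-(1-ethoxy-3-methylbut-2-en-1-yl)-4,6-dihydroxy-1-benzofuran-3(2H)-one | O=C1COc2cc(O)c(C(OCC)C=C(C)C)c(O)c12
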